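**Retrosynthetic overview**
- Last bond: the C8 ester, from the macrocyclic C8 alcohol and (2S,3R)-2,3-dimethyloxirane-2-carboxylic acid (Sharpless epoxidation of tiglyl alcohol, then oxidation).
- Key bond C7–C8: SmI2 ketyl-radical 10-exo macrocyclisation of a β,γ-epoxy aldehyde onto a γ-alkenyl α-(methoxymethyl)butenolide; loss of methoxide after the radical addition unveils the α-methylene lactone, so C7, C8, the carbocycle and the exo-methylene arise in one step.
- Acyclic precursor: the C1–C10 oxirane by Sharpless epoxidation of an allylic alcohol whose E-alkene comes from cross-metathesis of a butenolide diene with a 2-substituted acrolein.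
- Butenolide: prenol dianion allylation (Z-alkene), oxidation to the Z-enal, catalytic asymmetric alkynylation (C6), hydroalumination/iodination, carbonylative lactonisation.
- Ring order: butenolide, then macro-ring oxirane, then ten-membered carbocycle (radical step); the side-chain oxirane is attached last.

Assumption: atom labels C1–C15 follow germacrane numbering (lactone C6/C12, ester at C8, oxirane C1–C10, acetoxymethyl C14); (S,S)-ProPhenol is taken to direct the alkynylzinc to the Si face of the enal (giving 6R), and the mirror-image ligand is used if the facial sense proves opposite.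

**Route**

Step 1
Reactants: 1 3-methylbut-2-en-1-ol (prenol); 2 3-bromoprop-1-ene (allyl bromide)
Product: 4 (2Z)-3-methylhepta-2,6-dien-1-ol, via dilithiated prenol 3 (not isolated)
Conditions: n-BuLi (2.2 equiv), TMEDA, Et2O, 0 °C to rt; then 2, −78 °C to rt
Reagents that add atoms: none
Why: Hydroxyl-directed allylic lithiation removes a proton from the methyl group cis to CH2OLi, and the chelated Z-dianion is alkylated at its terminal carbon (dianion alkylation, as in the prenol-to-nerol synthesis), which fixes the Z geometry of C4=C5.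

Step 2
Reactants: 4 (2Z)-3-methylhepta-2,6-dien-1-ol
Product: 5 (2Z)-3-methylhepta-2,6-dienal
Conditions: TEMPO (10 mol%), PhI(OAc)2, CH2Cl2, 0 °C to rt
Reagents that add atoms: none
Why: Oxoammonium (TEMPO) oxidation of the allylic alcohol is near-neutral and gives the enal without Z-to-E isomerisation, as for nerol to neral.

Step 3
Reactants: 5 (2Z)-3-methylhepta-2,6-dienal; 6 3-methoxyprop-1-yne
Product: 8 (4R,5Z)-1-methoxy-6-methyldeca-5,9-dien-2-yn-4-ol, via alkynyl(methyl)zinc 7 (not isolated)
Conditions: (S,S)-ProPhenol (20 mol%), Me2Zn (3 equiv), Ph3P=O (40 mol%), toluene, 4 °C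
Reagents that add atoms: none
Why: Dinuclear zinc–ProPhenol catalysed alkynylation of an enal (Trost) delivers the alkynylzinc to one enantioface of the aldehyde and so sets C6 as R.

Step 4
Reactants: 8 (4R,5Z)-1-methoxy-6-methyldeca-5,9-dien-2-yn-4-ol
Product: 10 (2Z,4R,5Z)-2-iodo-1-methoxy-6-methyldeca-2,5,9-trien-4-ol, via cyclic vinylalanate 9 (not isolated)
Conditions: NaAlH2(OCH2CH2OMe)2, THF, 0 °C; then I2, −78 °C
Reagents that add atoms: iodine, II
Why: Alkoxide-directed trans-hydroalumination puts aluminium on the distal alkyne carbon inside a five-membered alanate, and iodinolysis with retention gives the Z-iodoalkene with iodine cis to the carbinol, C6 being untouched.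

Step 5
Reactants: 10 (2Z,4R,5Z)-2-iodo-1-methoxy-6-methyldeca-2,5,9-trien-4-ol
Product: 11 (5R)-3-(methoxymethyl)-5-[(1Z)-2-methylhexa-1,5-dien-1-yl]furan-2(5H)-one
Conditions: Pd(PPh3)4 (5 mol%), CO (1 atm), K2CO3, THF, rt
Reagents that add atoms: carbon monoxide, [C-]#[O+]
Why: Oxidative addition of zerovalent palladium to the vinyl iodide, CO insertion and capture of the acylpalladium by the cis hydroxyl close the butenolide (Cowell–Stille carbonylative lactonisation) without breaking a bond at C6.

Step 6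
Reactants: 12 4-[(tert-butyldimethylsilyl)oxy]butanal
Product: 13 4-[(tert-butyldimethylsilyl)oxy]-2-methylidenebutanal
Conditions: 37% aq. HCHO, pyrrolidine (10 mol%), EtCO2H (10 mol%), i-PrOH, 45 °C
Reagents that add atoms: formaldehyde, C=O
Why: Amine-catalysed Mannich condensation with formaldehyde followed by elimination (organocatalytic α-methylenation of aldehydes) gives the 2-substituted acrolein.

Step 7
Reactants: 11 (5R)-3-(methoxymethyl)-5-[(1Z)-2-methylhexa-1,5-dien-1-yl]furan-2(5H)-one; 13 4-[(tert-butyldimethylsilyl)oxy]-2-methylidenebutanal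
Product: 14 (2E,6Z)-2-{2-[(tert-butyldimethylsilyl)oxy]ethyl}-7-[(2R)-4-(methoxymethyl)-5-oxo-2,5-dihydrofuran-2-yl]-6-methylhepta-2,6-dienal
Conditions: second-generation Hoveyda–Grubbs catalyst (5 mol%), 13 (3 equiv), CH2Cl2, 40 °C
Reagents that add atoms: none
Why: Cross-metathesis of a terminal alkene with a 2-substituted acrolein gives the trisubstituted enal as the thermodynamic E isomer (C2 cis to C9), while the trisubstituted and electron-poor alkenes of 11 do not take part.

Step 8
Reactants: 14 (the E-enal)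
Product: 15 (5R)-5-[(1Z,5E)-8-[(tert-butyldimethylsilyl)oxy]-6-(hydroxymethyl)-2-methylocta-1,5-dien-1-yl]-3-(methoxymethyl)furan-2(5H)-one
Conditions: NaBH4, CeCl3·7H2O, MeOH, −78 °C
Reagents that add atoms: none
Why: Luche reduction delivers hydride 1,2 to the enal far faster than it attacks the butenolide.

Step 9
Reactants: 15 (the allylic alcohol)
Product: 17 [(2S,3S)-2-{2-[(tert-butyldimethylsilyl)oxy]ethyl}-3-{(3Z)-4-[(2R)-4-(methoxymethyl)-5-oxo-2,5-dihydrofuran-2-yl]-3-methylbut-3-en-1-yl}oxiran-2-yl]methyl acetate, via epoxy alcohol 16 (not isolated)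
Conditions: Ti(OiPr)4 (10 mol%), L-(+)-DIPT (12 mol%), t-BuOOH, 4 Å MS, CH2Cl2, −20 °C; then P(OMe)3; then Ac2O, Et3N, DMAP (cat.), −20 to 0 °C
Reagents that add atoms: tert-butyl hydroperoxide, CC(C)(C)OO; acetic anhydride, CC(=O)OC(C)=O
Why: Sharpless asymmetric epoxidation of the only allylic alcohol with L-(+)-tartrate sets the 1S,10S oxirane under reagent control (same sense as E-2-methylbut-2-en-1-ol giving the 2S,3S product), and in situ acetylation installs the C14 acetate.

Step 10
Reactants: 17 (the epoxy acetate silyl ether)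
Product: 18 [(2S,3S)-2-(2-hydroxyethyl)-3-{(3Z)-4-[(2R)-4-(methoxymethyl)-5-oxo-2,5-dihydrofuran-2-yl]-3-methylbut-3-en-1-yl}oxiran-2-yl]methyl acetate
Conditions: HF·pyridine, pyridine, THF, 0 °C
Reagents that add atoms: none
Why: Buffered fluoride desilylation removes the primary silyl ether while the acetate, oxirane and butenolide stay intact.

Step 11
Reactants: 18 (the primary alcohol)
Product: 19 [(2S,3S)-3-{(3Z)-4-[(2R)-4-(methoxymethyl)-5-oxo-2,5-dihydrofuran-2-yl]-3-methylbut-3-en-1-yl}-2-(2-oxoethyl)oxiran-2-yl]methyl acetate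
Conditions: Dess–Martin periodinane, NaHCO3, CH2Cl2, 0 °C; used crude at once
Reagents that add atoms: none
Why: Bicarbonate-buffered Dess–Martin oxidation gives the sensitive β,γ-epoxy aldehyde without exposing it to acid or amine base.

Step 12
Reactants: 19 (the epoxy aldehyde)
Product: 22 (1S,4Z,6R,7R,8R,10S)-14-acetoxy-1,10-epoxy-8-hydroxygermacra-4,11(13)-dien-12,6-olide, via samarium ketyl 20 (not isolated), via samarium enolate 21 (not isolated)
Conditions: SmI2 (2.5 equiv), THF, −78 to −20 °C, 19 added by syringe pump to 2 mM; then sat. aq. NH4Cl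
Reagents that add atoms: none
Why: Proposed new method: one-electron reduction of the aldehyde gives a nucleophilic samarium ketyl that adds 10-exo-trig to the electron-poor β-carbon (C7) of the butenolide, the resulting α-carbonyl radical is reduced to a trivalent samarium enolate, and this expels methoxide (E1cB) to give the α-methylene lactone; C7 is set because only attack anti to the C5 side chain keeps the C5–C6–C7–C8 segment antiperiplanar in the forming ring (trans-fused lactone), and C8 is expected to be R from a transition state in which trivalent samarium bridges the ketyl oxygen and the lactone oxygens; the closest known reactions are SmI2 ketyl–olefin cyclisations onto enoates and butenolides (up to eight-membered rings), radical addition–elimination on 2-(alkoxymethyl)acrylates and β-elimination of samarium enolates.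

Step 13
Reactants: 23 (2E)-2-methylbut-2-en-1-ol
Product: 24 [(2R,3R)-2,3-dimethyloxiran-2-yl]methanol
Conditions: Ti(OiPr)4 (10 mol%), D-(−)-DIPT (12 mol%), t-BuOOH, 4 Å MS, CH2Cl2, −20 °C
Reagents that add atoms: tert-butyl hydroperoxide, CC(C)(C)OO
Why: Sharpless asymmetric epoxidation with D-(−)-tartrate gives the 2R,3R epoxy alcohol, the cis methyl groups following from the E alkene.

Step 14
Reactants: 24 [(2R,3R)-2,3-dimethyloxiran-2-yl]methanol
Product: 26 (2S,3R)-2,3-dimethyloxirane-2-carboxylic acid, via epoxy aldehyde 25 (not isolated)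
Conditions: TEMPO (20 mol%), PhI(OAc)2 (2.2 equiv), MeCN/H2O (1:1), rt
Reagents that add atoms: water, O
Why: TEMPO/PhI(OAc)2 oxidation in aqueous acetonitrile takes the primary alcohol through the aldehyde hydrate to the acid without opening the oxirane (the descriptor at C2 changes only because the CIP ranks change).

Step 15
Reactants: 22 (the macrocyclic C8 alcohol); 26 (2S,3R)-2,3-dimethyloxirane-2-carboxylic acid
Product: 28 (1S,4Z,6R,7R,8R,10S)-14-acetoxy-1,10-epoxy-12-oxogermacra-4,11(13)-dien-12,6-olid-8-yl (2S,3R)-2,3-dimethyloxirane-2-carboxylate, via mixed anhydride 27 (not isolated)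
Conditions: 2,4,6-trichlorobenzoyl chloride, Et3N, toluene, rt; then 22, DMAP, rt
Reagents that add atoms: none
Why: Yamaguchi esterification through the mixed anhydride acylates the hindered C8 hydroxyl with retention at C8 and is mild enough for the α-methylene lactone, acetate and both oxiranes.

**Compound list**

1 | 3-methylbut-2-en-1-ol (prenol) | CC(C)=CCO | starting material
2 | 3-bromoprop-1-ene (allyl bromide) | C=CCBr | starting material
3 | dilithiated prenol, lithium (2Z)-4-lithio-3-methylbut-2-en-1-olate (not isolated) | [Li]C/C(C)=C\CO[Li] | intermediate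
4 | (2Z)-3-methylhepta-2,6-dien-1-ol | C=CCC/C(C)=C\CO | intermediate
5 | (2Z)-3-methylhepta-2,6-dienal | C=CCC/C(C)=C\C=O | intermediate
6 | 3-methoxyprop-1-yne | COCC#C | starting material
7 | (3-methoxyprop-1-yn-1-yl)(methyl)zinc (not isolated) | COCC#C[Zn]C | intermediate
8 | (4R,5Z)-1-methoxy-6-methyldeca-5,9-dien-2-yn-4-ol | COCC#C[C@H](O)/C=C(/C)CCC=C | intermediate
9 | cyclic vinylalanate, sodium bis(2-methoxyethoxy) oxa-aluminacyclopentene ate complex (not isolated) | COCC1=C[C@@H](/C=C(/C)CCC=C)O[Al-]1(OCCOC)OCCOC.[Na+] | intermediate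
10 | (2Z,4R,5Z)-2-iodo-1-methoxy-6-methyldeca-2,5,9-trien-4-ol | COC/C(I)=C/[C@H](O)/C=C(/C)CCC=C | intermediate
11 | (5R)-3-(methoxymethyl)-5-[(1Z)-2-methylhexa-1,5-dien-1-yl]furan-2(5H)-one | COCC1=C[C@@H](/C=C(/C)CCC=C)OC1=O | intermediate
12 | 4-[(tert-butyldimethylsilyl)oxy]butanal | O=CCCCO[Si](C)(C)C(C)(C)C | starting material
13 | 4-[(tert-butyldimethylsilyl)oxy]-2-methylidenebutanal | C=C(C=O)CCO[Si](C)(C)C(C)(C)C | intermediate
14 | (2E,6Z)-2-{2-[(tert-butyldimethylsilyl)oxy]ethyl}-7-[(2R)-4-(methoxymethyl)-5-oxo-2,5-dihydrofuran-2-yl]-6-methylhepta-2,6-dienal | O=C/C(CCO[Si](C)(C)C(C)(C)C)=C/CC/C(C)=C\[C@@H]1C=C(COC)C(=O)O1 | intermediate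
15 | (5R)-5-[(1Z,5E)-8-[(tert-butyldimethylsilyl)oxy]-6-(hydroxymethyl)-2-methylocta-1,5-dien-1-yl]-3-(methoxymethyl)furan-2(5H)-one | OC/C(CCO[Si](C)(C)C(C)(C)C)=C/CC/C(C)=C\[C@@H]1C=C(COC)C(=O)O1 | intermediate
16 | [(2S,3S)-2-{2-[(tert-butyldimethylsilyl)oxy]ethyl}-3-{(3Z)-4-[(2R)-4-(methoxymethyl)-5-oxo-2,5-dihydrofuran-2-yl]-3-methylbut-3-en-1-yl}oxiran-2-yl]methanol (not isolated) | OC[C@]1(CCO[Si](C)(C)C(C)(C)C)O[C@H]1CC/C(C)=C\[C@@H]2C=C(COC)C(=O)O2 | intermediate
17 | acetate of 16 | CC(=O)OC[C@]1(CCO[Si](C)(C)C(C)(C)C)O[C@H]1CC/C(C)=C\[C@@H]2C=C(COC)C(=O)O2 | intermediate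
18 | [(2S,3S)-2-(2-hydroxyethyl)-3-{(3Z)-4-[(2R)-4-(methoxymethyl)-5-oxo-2,5-dihydrofuran-2-yl]-3-methylbut-3-en-1-yl}oxiran-2-yl]methyl acetate | CC(=O)OC[C@]1(CCO)O[C@H]1CC/C(C)=C\[C@@H]2C=C(COC)C(=O)O2 | intermediate
19 | [(2S,3S)-3-{(3Z)-4-[(2R)-4-(methoxymethyl)-5-oxo-2,5-dihydrofuran-2-yl]-3-methylbut-3-en-1-yl}-2-(2-oxoethyl)oxiran-2-yl]methyl acetate | CC(=O)OC[C@]1(CC=O)O[C@H]1CC/C(C)=C\[C@@H]2C=C(COC)C(=O)O2 | intermediate
20 | samarium ketyl of 19, C8 radical with O–SmI2 (not isolated) | CC(=O)OC[C@]1(C[CH]O[Sm](I)I)O[C@H]1CC/C(C)=C\[C@@H]2C=C(COC)C(=O)O2 | intermediate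
21 | cyclised trivalent samarium enolate with C13 methoxy still in place (not isolated) | COCC1=C(O[Sm](I)I)O[C@@H]2/C=C(/C)CC[C@@H]3O[C@]3(COC(C)=O)C[C@@H](O[Sm](I)I)[C@@H]12 | intermediate
22 | (1S,4Z,6R,7R,8R,10S)-14-acetoxy-1,10-epoxy-8-hydroxygermacra-4,11(13)-dien-12,6-olide | C=C1C(=O)O[C@@H]2/C=C(/C)CC[C@@H]3O[C@]3(COC(C)=O)C[C@@H](O)[C@@H]12 | intermediate
23 | (2E)-2-methylbut-2-en-1-ol | C/C=C(\C)CO | starting material
24 | [(2R,3R)-2,3-dimethyloxiran-2-yl]methanol | OC[C@@]1(C)O[C@@H]1C | intermediate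
25 | (2S,3R)-2,3-dimethyloxirane-2-carbaldehyde (not isolated) | O=C[C@@]1(C)O[C@@H]1C | intermediate
26 | (2S,3R)-2,3-dimethyloxirane-2-carboxylic acid | OC(=O)[C@@]1(C)O[C@@H]1C | intermediate
27 | (2S,3R)-2,3-dimethyloxirane-2-carboxylic 2,4,6-trichlorobenzoic anhydride (not isolated) | O=C(OC(=O)c1c(Cl)cc(Cl)cc1Cl)[C@@]1(C)O[C@@H]1C | intermediate
28 | (1S,4Z,6R,7R,8R,10S)-14-acetoxy-1,10-epoxy-12-oxogermacra-4,11(13)-dien-12,6-olid-8-yl (2S,3R)-2,3-dimethyloxirane-2-carboxylate | C=C1C(=O)O[C@@H]2/C=C(/C)CC[C@@H]3O[C@]3(COC(C)=O)C[C@@H](OC(=O)[C@@]3(C)O[C@@H]3C)[C@@H]12 | target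

**Step count and risks**

Total step count: 15. Longest linear sequence: 12 (steps 1–5, 7–12, 15).

Step 12 (most likely to fail: ten-membered ring closure and the C8 configuration). If the non-chelated transition state wins, the same radical addition from 19 runs through the C8-epimeric samarium enolate F1 to the 8S alcohol F2. F2 is then not discarded: Mitsunobu esterification with acid 26 (PPh3, DIAD, toluene, 0 °C) inverts C8 and gives the target directly. This fallback sets out from 19 and comes back to the route at 28; step 15 is then not needed.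

Step 3 (enantioselectivity and Z-integrity with a β,β-disubstituted Z-enal). The fallback sets out from 5 and comes back at 8. The lithium acetylide F3 (from 6 and n-BuLi, THF, −78 °C) is added to 5 to give the racemic alcohol F4. Dess–Martin oxidation gives the ynone F5. Reduction with (R)-2-methyl-CBS-oxazaborolidine and catecholborane (toluene, −78 °C), in which the alkynyl group acts as the small substituent, then gives 8.

Step 7 (cross-metathesis with a hindered 2-substituted acrolein). The fallback replaces metathesis by a carbonyl condensation; it sets out from 11 and comes back at 14. OsO4 (2 mol%)/NaIO4 with 2,6-lutidine in dioxane/H2O cleaves the terminal alkene, the other two alkenes being deactivated by the allylic or conjugated lactone oxygen and more hindered, to give the aldehyde F6. Mukaiyama aldol addition of the silyl enol ether F7 (from 12 with TMSCl, Et3N, DMF) with BF3·OEt2 at −78 °C gives the aldol F8. Dehydration with MsCl/Et3N gives the E-enal 14.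

**Further compounds**

F1 | step 12 | C8-epimeric trivalent samarium enolate (not isolated) | COCC1=C(O[Sm](I)I)O[C@@H]2/C=C(/C)CC[C@@H]3O[C@]3(COC(C)=O)C[C@H](O[Sm](I)I)[C@@H]12
F2 | step 12 | (1S,4Z,6R,7R,8S,10S)-14-acetoxy-1,10-epoxy-8-hydroxygermacra-4,11(13)-dien-12,6-olide | C=C1C(=O)O[C@@H]2/C=C(/C)CC[C@@H]3O[C@]3(COC(C)=O)C[C@H](O)[C@@H]12
F3 | step 3 | (3-methoxyprop-1-yn-1-yl)lithium | COCC#C[Li]
F4 | step 3 | racemic (5Z)-1-methoxy-6-methyldeca-5,9-dien-2-yn-4-ol | COCC#CC(O)/C=C(/C)CCC=C
F5 | step 3 | (5Z)-1-methoxy-6-methyldeca-5,9-dien-2-yn-4-one | COCC#CC(=O)/C=C(/C)CCC=C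
F6 | step 7 | (4Z)-5-[(2R)-4-(methoxymethyl)-5-oxo-2,5-dihydrofuran-2-yl]-4-methylpent-4-enal | O=CCC/C(C)=C\[C@@H]1C=C(COC)C(=O)O1
F7 | step 7 | tert-butyldimethyl{[4-(trimethylsilyloxy)but-3-en-1-yl]oxy}silane (E/Z mixture) | C[Si](C)(C)OC=CCCO[Si](C)(C)C(C)(C)C
F8 | step 7 | 2-{2-[(tert-butyldimethylsilyl)oxy]ethyl}-3-hydroxy-7-[(2R)-4-(methoxymethyl)-5-oxo-2,5-dihydrofuran-2-yl]-6-methylhept-6-enal (6Z, diastereomer mixture at C2 and C3) | O=CC(CCO[Si](C)(C)C(C)(C)C)C(O)CC/C(C)=C\[C@@H]1C=C(COC)C(=O)O1
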